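## The problem

The target is a linear trimer of three (−)-epicatechin 3-O-gallate units joined by two C4→C8 interflavan bonds, from C4 of the top unit to C8 of the middle unit and from C4 of the middle unit to C8 of the bottom unit. It has eight stereocentres: every unit is 2R,3R (2,3-cis), and C4 of the top and middle units carries its aryl substituent trans to the neighbouring C3 oxygen. C3 can therefore control C4 within a unit, and the C2/C3 pairs of the middle and bottom units can be bought as (−)-epicatechin, but nothing in the rest of the molecule can control C2 and C3 of a top unit that is built rather than bought. Each interflavan bond must go to C8 and not to C6 of an A ring that offers both, and oligomerisation must be avoided. The twenty-one phenolic hydroxyls (nine of them in pyrogallol arrays) oxidise in air and, as free phenols, let ring C open and C2 epimerise under base; the interflavan bonds ionise under strong acid, and the gallates migrate or hydrolyse under base. The phenols must therefore stay benzylated until a final neutral hydrogenolysis. The enabling feature is that C4 of the top unit sits on C8 of the middle A ring, ortho to O1 and to the C7 oxygen and para to the C5 oxygen, so a cation there is stabilised like a quinone methide. The top A ring, a phloroglucinol diether, is tethered to this carbon through O1–C2–C3 with an ortho carbon placed for a six-membered closure, and the C3 gallate carbonyl lies 1,2 to the cation and can bridge it.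

## Retrosynthesis

**23 ⇐ 22.** The last cut removes the twenty-one benzyl ethers of the fully protected tri-gallate 22. Benzyl is the only phenol protecting group that comes off under neutral conditions that leave esters, benzylic C2–O1 bonds and interflavan bonds alone. The forward step is a single hydrogenolysis with no later handling of air-sensitive intermediates.

**22 ⇐ 20 (through 21).** The C4–C4a bond of the top unit is cut, opening its ring C. This gives carbinol 20, in which the top unit is an open chain on C8 of the middle unit: C2 aryl ether, C3 gallate, C4 hydroxyl. The neighbouring cut, the interflavan bond itself, would ask an intermolecular Friedel–Crafts reaction to choose C8 over C6 and to stop at the trimer. The chosen cut makes the step intramolecular, uses two equivalent ortho carbons, and lets the C3 ester set C4. The two spectator C3 oxygens of the middle and bottom units already carry their gallates in 20, so nothing but hydrogenolysis follows the closure. The forward reaction must ionise only C4, pass through the trans-dioxolanium ion 21, and use the phloroglucinol ether ring as nucleophile.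

**20 ⇐ 19 ⇐ 18.** Three ester C–O bonds are cut, which leads to tetraol 19; the three acyl groups come from a benzyl-protected gallic acid that is bought and used as a reagent, one equivalent for each C3 hydroxyl. Three O–Si bonds are then cut to tris-silyl ether 18. Putting all three gallates on in one operation replaces a separate top galloylation and a later double galloylation. It requires the hindered C4 hydroxyl of 19 to stay free, and an ester formed there would still be a leaving group for the key step.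

**18 ⇐ 6 (as 17) + 16.** The C4(top)–C8(middle) bond is cut to aryllithium 17, made from bromide 6, and aldehyde 16. The interflavan bond is thus made by a polar addition at a carbon that already carries the metal, so no 4→6 isomer and no oligomer can form. The new carbinol centre need not be controlled because step 15 erases it. An aldehyde is preferred to an acyl derivative because it gives the carbinol oxidation level directly and never places a ketone next to the epimerisable C3 and the β-aryloxy group.

**16 ⇐ 15 ⇐ 14 ⇐ 13.** The aldehyde carbon is traced to a vinyl group (C=C cleavage), and the C3 silyl ether to the methoxymethyl ether of 13 through alcohol 14. The acetal comes from the allylboration reagent. The exchange for silicon is made on the small fragment, where acid is harmless, so one fluoride treatment can later free all three C3 hydroxyls without acid near the ionisable C4 carbinol.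

**13 ⇐ 12 + 8.** The O1–C8a aryl ether bond is cut to alcohol 12 and 1,3-bis(benzyloxy)-5-iodobenzene 8 (from 5-iodoresorcinol 7). Forming this bond at the aryl carbon leaves the benzylic C–O bond of 12 untouched and so keeps C2 intact. The alternative, displacement at the electron-rich benzylic carbon by a phenol, risks ionisation and racemisation.

**12 ⇐ 9 + 10 (through 11).** The C2–C3 bond is cut to 3,4-bis(benzyloxy)benzaldehyde 9 and allyl methoxymethyl ether 10, joined by asymmetric γ-alkoxyallylboration via borane 11. This sets both top-unit stereocentres in one step with the two oxygens already differentiated. A cinnamate dihydroxylation would give the same syn diol without that differentiation.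

**6 ⇐ 5 + 3; 5 ⇐ 4 ⇐ 3 ⇐ 2 ⇐ 1.** The middle C4–bottom C8 bond is cut to the 4-(2-ethoxyethoxy)-8-bromo electrophile 5 and the nucleophile 3. Both derive from (−)-epicatechin 1 through tetrabenzyl ether 2, silyl ether 3 and C4 ether 4. This is the standard flavan-4-yl cation coupling: the C3 silyloxy group directs the nucleophile trans, and the C8 bromine blocks self-condensation and later becomes the lithiation site. Five of the eight stereocentres come from this branch at the cost of one substrate-controlled step.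

## Roads not taken

**Alternative 1:** The cut goes through the middle A ring, which would be made by a cyclobutenone–alkyne benzannulation. 3-(Benzyloxy)cyclobut-2-enone A2 would open on heating to a vinylketene, add to the C4 alkynyl silyl ether of a complete top unit A3, and electrocyclise to the 2-substituted 5-benzyloxy-3-siloxyphenol A1.
- Merits: the 4→8 connectivity is fixed by construction. The top unit comes entirely from epicatechin, with C4 set by trans substitution of a C4 ether, so no reagent-controlled stereocentre is needed. This is better than the chosen plan, which has to make C2 and C3 of the top unit by allylboration.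
- Weak points: A1 is only a phenol. The whole pyran ring of the middle unit (C2, C3, C4 and the bond to the bottom unit) must still be built on it, so three stereocentres that epicatechin supplies for free are made anew. A hindered secondary siloxyalkyne must also survive the thermal cascade.
- Comparison: the chosen plan buys the middle and bottom units intact, builds only three centres, and reaches the full skeleton in far fewer steps.

**Alternative 2:** The cut is the C2–C3 bond of the top unit. Diene A5, which has an α-aryl vinyl ether on O1 and a vinyl group on C4, would undergo ring-closing metathesis with second-generation Grubbs catalyst to the flav-2-ene trimer A4. Glycal-type oxygenation would follow.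
- Merits: the closure is neutral, exposes no interflavan bond to Lewis acid, and raises no question of which arene attacks. In these respects it is more predictable than a cation cyclisation.
- Weak points: C4 of A5 is a diaryl(vinyl)methine that must be set enantioselectively before closure, with no neighbour to direct it. Hydroboration of A4 places the C3 oxygen trans to the C2 aryl group (catechin-type). An oxidation–reduction inversion at C3 and a separate galloylation would therefore follow on the trimer. The 1,1-disubstituted enol ether is a reluctant metathesis partner and is acid-labile.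
- Comparison: the chosen plan delivers C3 at the right oxidation level, already acylated and with the right configuration, and has one step after the closure.

**Alternative 3:** The cut is the O1–C2 bond of the top unit. In epoxide A7, the ortho phenol would open the cis-2,3-epoxide at its benzylic carbon with inversion under pyridinium p-toluenesulfonate, giving trimer A6 with a free top C3 hydroxyl.
- Merits: C2 would be set stereospecifically from alkene geometry and the closure forms a C–O bond under very mild acid. In these respects it is at least as good as the chosen closure.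
- Weak points: A7 needs a Z-alkene epoxidised on the correct face relative to an existing C4 stereocentre, which is acyclic 1,2-induction of uncertain sense. That C4 centre must itself be set earlier without help. An epoxide benzylic to a dialkoxyphenyl ring tends to open by ionisation, which erodes the inversion. One ortho phenol must be kept free on an otherwise benzylated ring. A final galloylation is still needed.
- Comparison: the chosen plan sets C4 last and under control of C3, sets C2 in a step that never breaks the benzylic C–O bond, and needs no selective phenol protection.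

Key step: step 15

Remark: 5-iodobenzene-1,3-diol, allyl methoxymethyl ether, 3,4-bis(benzyloxy)benzaldehyde and (−)-Ipc2BOMe (Ipc = isopinocampheyl, from (+)-α-pinene) are taken as purchasable. 3,4,5-Tris(benzyloxy)benzoic acid, the acyl donor of step 14, is also bought; like benzyl bromide it is a reagent that enters the product more than once and carries no compound number.

## Route

Flavan numbering (C2, C3, C4, A ring) is used for the future top unit throughout.

Step 1
Reactants: 1 (−)-epicatechin
Product: 2 5,7,3′,4′-tetra-O-benzyl-(−)-epicatechin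
Conditions: BnBr, K2CO3, DMF, 0 °C to rt
Reagents that add atoms: benzyl bromide, BrCc1ccccc1
Why: Williamson etherification of the four phenols; the secondary C3 alcohol is not deprotonated by K2CO3, and low temperature under inert gas limits C-benzylation and C2 epimerisation.

Step 2
Reactants: 2 5,7,3′,4′-tetra-O-benzyl-(−)-epicatechin
Product: 3 5,7,3′,4′-tetra-O-benzyl-3-O-(tert-butyldimethylsilyl)-(−)-epicatechin
Conditions: TBSCl, imidazole, DMF, rt
Reagents that add atoms: tert-butyldimethylsilyl chloride, CC(C)(C)[Si](C)(C)Cl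
Why: Imidazole-promoted silylation of the only free hydroxyl; 3 serves both as the nucleophile of step 5 and as the source of the electrophile.

Step 3
Reactants: 3 5,7,3′,4′-tetra-O-benzyl-3-O-(tert-butyldimethylsilyl)-(−)-epicatechin
Product: 4 (2R,3R,4S)-5,7,3′,4′-tetra-O-benzyl-3-O-(tert-butyldimethylsilyl)-4-(2-ethoxyethoxy)epicatechin (C4 ether trans to the C3 silyloxy group)
Conditions: DDQ, EtOCH2CH2OH, CH2Cl2, rt
Reagents that add atoms: 2-ethoxyethanol, CCOCCO
Why: DDQ benzylic oxidation: hydride abstraction at C4 gives the A-ring-stabilised cation, which the alcohol traps anti to the C3 substituent; the C4 configuration is lost again on ionisation in step 5.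

Step 4
Reactants: 4 (2R,3R,4S)-5,7,3′,4′-tetra-O-benzyl-3-O-(tert-butyldimethylsilyl)-4-(2-ethoxyethoxy)epicatechin
Product: 5 (2R,3R,4S)-5,7,3′,4′-tetra-O-benzyl-8-bromo-3-O-(tert-butyldimethylsilyl)-4-(2-ethoxyethoxy)epicatechin
Conditions: NBS, CH2Cl2, −40 °C to rt
Reagents that add atoms: N-bromosuccinimide, O=C1CCC(=O)N1Br
Why: Electrophilic aromatic bromination; C8, flanked by O1 and one benzyloxy group, is more reactive than C6 between two benzyloxy groups, as is usual for benzylated flavan A rings.

Step 5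
Reactants: 5 (2R,3R,4S)-5,7,3′,4′-tetra-O-benzyl-8-bromo-3-O-(tert-butyldimethylsilyl)-4-(2-ethoxyethoxy)epicatechin; 3 5,7,3′,4′-tetra-O-benzyl-3-O-(tert-butyldimethylsilyl)-(−)-epicatechin
Product: 6 5,7,3′,4′-tetra-O-benzyl-8-bromo-3-O-TBS-epicatechin-(4β→8)-5,7,3′,4′-tetra-O-benzyl-3-O-TBS-epicatechin (8-bromo dimer; the brominated unit is the future middle unit)
Conditions: 3 (3 equiv), TMSOTf (cat.), 4 Å molecular sieves, CH2Cl2, −78 °C; Et3N
Reagents that add atoms: none
Why: Lewis-acid-catalysed Friedel–Crafts coupling of a flavan-4-yl cation; C8 of excess 3 should attack anti to the axial C3 silyloxy group, setting the middle C4 centre 3,4-trans, while the bromine blocks self-condensation of 5.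

Step 6
Reactants: 7 5-iodobenzene-1,3-diol
Product: 8 1,3-bis(benzyloxy)-5-iodobenzene
Conditions: BnBr, K2CO3, DMF, rt
Reagents that add atoms: benzyl bromide, BrCc1ccccc1
Why: Williamson etherification of both phenols; the iodide is the handle for step 8.

Step 7
Reactants: 9 3,4-bis(benzyloxy)benzaldehyde; 10 allyl methoxymethyl ether
Product: 12 (1R,2R)-1-[3,4-bis(benzyloxy)phenyl]-2-(methoxymethoxy)but-3-en-1-ol, via (Z)-alkoxyallylborane 11 (not isolated)
Conditions: 10, s-BuLi, THF, −78 °C; (−)-Ipc2BOMe; BF3·OEt2; 9, −78 °C; NaOH, H2O2, rt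
Reagents that add atoms: none
Why: Brown asymmetric γ-alkoxyallylboration: the chelated Z allyl anion of 10 is trapped on boron to give 11, whose Z geometry is translated by a chair Zimmerman–Traxler transition state into the syn relationship (the 2,3-cis pair of the flavan), and the isopinocampheyl groups from (+)-α-pinene should direct attack to the si face of the aldehyde, giving 1R,2R.

Step 8
Reactants: 12 (1R,2R)-1-[3,4-bis(benzyloxy)phenyl]-2-(methoxymethoxy)but-3-en-1-ol; 8 1,3-bis(benzyloxy)-5-iodobenzene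
Product: 13 (1R,2R)-1-[3,4-bis(benzyloxy)phenyl]-1-[3,5-bis(benzyloxy)phenoxy]-2-(methoxymethoxy)but-3-ene
Conditions: CuI (cat.), 3,4,7,8-tetramethyl-1,10-phenanthroline (cat.), Cs2CO3, 4 Å molecular sieves, toluene, 90 °C
Reagents that add atoms: none
Why: Copper-catalysed Ullmann-type C–O coupling of a secondary alcohol with an aryl iodide; the bond is made at the aryl carbon, so the benzylic C–O bond and the C2 configuration are retained.

Step 9
Reactants: 13 (1R,2R)-1-[3,4-bis(benzyloxy)phenyl]-1-[3,5-bis(benzyloxy)phenoxy]-2-(methoxymethoxy)but-3-ene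
Product: 14 (1R,2R)-1-[3,4-bis(benzyloxy)phenyl]-1-[3,5-bis(benzyloxy)phenoxy]but-3-en-2-ol
Conditions: Me2BBr, CH2Cl2, −78 °C; aq. NaHCO3
Reagents that add atoms: none
Why: Acetal cleavage by a bromoborane: boron activates the methoxymethyl acetal and bromide gives the bromomethyl ether, which hydrolyses on work-up; at −78 °C benzyl aryl ethers and the benzylic aryl ether should not react.

Step 10
Reactants: 14 (1R,2R)-1-[3,4-bis(benzyloxy)phenyl]-1-[3,5-bis(benzyloxy)phenoxy]but-3-en-2-ol
Product: 15 (1R,2R)-1-[3,4-bis(benzyloxy)phenyl]-1-[3,5-bis(benzyloxy)phenoxy]-2-(tert-butyldimethylsilyloxy)but-3-ene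
Conditions: TBSCl, imidazole, DMF, 40 °C
Reagents that add atoms: tert-butyldimethylsilyl chloride, CC(C)(C)[Si](C)(C)Cl
Why: Silylation of the secondary allylic alcohol; the silyl ether tolerates the aryllithium of step 12 and is removed with the other two in step 13.

Step 11
Reactants: 15 (1R,2R)-1-[3,4-bis(benzyloxy)phenyl]-1-[3,5-bis(benzyloxy)phenoxy]-2-(tert-butyldimethylsilyloxy)but-3-ene
Product: 16 (2S,3R)-3-[3,4-bis(benzyloxy)phenyl]-3-[3,5-bis(benzyloxy)phenoxy]-2-(tert-butyldimethylsilyloxy)propanal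
Conditions: OsO4 (cat.), NaIO4, 2,6-lutidine, dioxane/H2O, rt
Reagents that add atoms: osmium tetroxide, O=[Os](=O)(=O)=O (oxygen carrier, regenerated by sodium periodate, [Na+].[O-]I(=O)(=O)=O)
Why: Lemieux–Johnson cleavage (dihydroxylation, then periodate cleavage) of the terminal alkene; it is chosen over ozonolysis because ozone would attack the phloroglucinol diether ring, and the buffered, epimerisable aldehyde is used crude.

Step 12
Reactants: 6 8-bromo dimer; 16 (2S,3R)-3-[3,4-bis(benzyloxy)phenyl]-3-[3,5-bis(benzyloxy)phenoxy]-2-(tert-butyldimethylsilyloxy)propanal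
Product: 18 tris-silyl carbinol (the debrominated dimer of 6 carrying on C8 of its upper unit a 1-hydroxy-2-(tert-butyldimethylsilyloxy)-3-[3,4-bis(benzyloxy)phenyl]-3-[3,5-bis(benzyloxy)phenoxy]propyl chain; C2 and C3 as in 16; both C4 carbinol epimers), via 8-lithio dimer 17 (not isolated)
Conditions: 6, t-BuLi, THF, −78 °C; then 16, −78 °C; aq. NH4Cl
Reagents that add atoms: none
Why: Bromine–lithium exchange, which outruns benzylic deprotonation at −78 °C and has precedent for 8-bromo benzylated flavan silyl ethers, followed by 1,2-addition to the aldehyde; this fixes the 4→8 connectivity, and the uncontrolled carbinol centre is erased in step 15.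

Step 13
Reactants: 18 tris-silyl carbinol
Product: 19 tetraol: 18 with all three silyl ethers cleaved (free C3 hydroxyls on the middle, bottom and open top units, free C4 hydroxyl)
Conditions: TBAF, THF, rt to 45 °C
Reagents that add atoms: none
Why: Fluoride desilylation driven by the Si–F bond; no acid is present, so the ionisable C4 carbinol survives, and any silyl migration during step 12 is irrelevant because all three groups are removed.

Step 14
Reactants: 19 tetraol
Product: 20 tris-gallate carbinol: 19 with the three C3 hydroxyls esterified by 3,4,5-tris(benzyloxy)benzoyl groups and the C4 hydroxyl free (both C4 epimers)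
Conditions: 3,4,5-tris(benzyloxy)benzoic acid (3.3 equiv), DCC (3.5 equiv), DMAP, CH2Cl2, 0 °C to rt
Reagents that add atoms: 3,4,5-tris(benzyloxy)benzoic acid, OC(=O)c1cc(OCc2ccccc2)c(OCc2ccccc2)c(OCc2ccccc2)c1
Why: Threefold Steglich esterification that consumes one equivalent of the acid per C3 hydroxyl, the water going to DCC; the C4 hydroxyl, benzylic to a 2,6-dioxygenated arene and next to the new C3 ester, is the most hindered of the four and should remain free when the acid is limited to a slight excess over three equivalents.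

Step 15
Reactants: 20 tris-gallate carbinol
Product: 22 perbenzylated procyanidin C1 3,3′,3″-tri-O-gallate (all twenty-one phenols as benzyl ethers), via trans-dioxolanium ion 21 (not isolated)
Conditions: Zn(OTf)2, 4 Å molecular sieves, CH2Cl2, 0 °C to rt
Reagents that add atoms: none
Why: Zn(OTf)2 ionises the C4 hydroxyl, and both epimers give the same benzylic cation, delocalised into the middle A ring through its two ortho oxygens and one para oxygen. The C3 gallate carbonyl captures this cation reversibly as the 1,3-dioxolan-2-ylium ion 21, and because that capture equilibrates through the open cation, the trans-4,5-disubstituted isomer should prevail. The tethered 3,5-bis(benzyloxy)phenyl ether then attacks C4 through one of its two equivalent ortho carbons, anti to the departing carbonyl oxygen, in a 6-exo-tet Friedel–Crafts closure that forms C4–C4a and ring C of the top unit (6-exo-trig if the open quinone methide ion is the species attacked), and proton loss restores the arene. Inversion at C4 of the trans ion places the middle unit trans to the C3 ester, so the one new stereocentre is controlled by C3 through the gallate, reinforced by a chair-like transition state with the C2 aryl group equatorial. The closest known reaction types are the acid-promoted cyclisation of benzylic carbinols onto aryl ethers to 4-arylchromans, the flavan-4-yl cation coupling of step 5, and the 1,2-trans direction by acyloxy participation in glycosylation. The step needs ionisation at C4 and not at C2, which is secured because the C2 cation would be a simple alkoxybenzyl ion destabilised by the adjacent acyloxy carbon. It needs attack at C4 and not C3 of 21, secured by the benzylic character of C4, and attack by the phloroglucinol ether ring and not the catechol ring, secured by the much higher nucleophilicity of the former and the five-membered ring the latter would have to form. The gallates of the middle and bottom units and the existing interflavan bond should be spectators under this mild Lewis acid.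

Step 16
Reactants: 22 perbenzylated procyanidin C1 3,3′,3″-tri-O-gallate
Product: 23 procyanidin C1 3,3′,3″-tri-O-gallate
Conditions: H2 (1 atm), Pd(OH)2 on carbon, THF/MeOH/H2O, rt
Reagents that add atoms: none
Why: Catalytic hydrogenolysis of the twenty-one benzyl aryl ethers under neutral conditions; aryl esters, the benzylic C2–O1 bonds and the interflavan bonds are not cleaved at atmospheric pressure in this compound class.

## Compound list

1 | (−)-epicatechin | O[C@@H]1Cc2c(O)cc(O)cc2O[C@@H]1c1ccc(O)c(O)c1 | starting material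
2 | 5,7,3′,4′-tetra-O-benzyl-(−)-epicatechin | O[C@@H]1Cc2c(OCc9ccccc9)cc(OCc9ccccc9)cc2O[C@@H]1c7ccc(OCc9ccccc9)c(OCc9ccccc9)c7 | intermediate
3 | 5,7,3′,4′-tetra-O-benzyl-3-O-(tert-butyldimethylsilyl)-(−)-epicatechin | CC(C)(C)[Si](C)(C)O[C@@H]1Cc2c(OCc9ccccc9)cc(OCc9ccccc9)cc2O[C@@H]1c7ccc(OCc9ccccc9)c(OCc9ccccc9)c7 | intermediate
4 | (2R,3R,4S)-5,7,3′,4′-tetra-O-benzyl-3-O-(tert-butyldimethylsilyl)-4-(2-ethoxyethoxy)epicatechin | CC(C)(C)[Si](C)(C)O[C@@H]1[C@@H](OCCOCC)c2c(OCc9ccccc9)cc(OCc9ccccc9)cc2O[C@@H]1c7ccc(OCc9ccccc9)c(OCc9ccccc9)c7 | intermediate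
5 | (2R,3R,4S)-5,7,3′,4′-tetra-O-benzyl-8-bromo-3-O-(tert-butyldimethylsilyl)-4-(2-ethoxyethoxy)epicatechin | CC(C)(C)[Si](C)(C)O[C@@H]1[C@@H](OCCOCC)c2c(OCc9ccccc9)cc(OCc9ccccc9)c(Br)c2O[C@@H]1c7ccc(OCc9ccccc9)c(OCc9ccccc9)c7 | intermediate
6 | 8-bromo dimer: 5,7,3′,4′-tetra-O-benzyl-8-bromo-3-O-TBS-epicatechin-(4β→8)-5,7,3′,4′-tetra-O-benzyl-3-O-TBS-epicatechin | CC(C)(C)[Si](C)(C)O[C@@H]1[C@@H](c2c(OCc9ccccc9)cc(OCc9ccccc9)c3c2O[C@H](c7ccc(OCc9ccccc9)c(OCc9ccccc9)c7)[C@H](O[Si](C)(C)C(C)(C)C)C3)c2c(OCc9ccccc9)cc(OCc9ccccc9)c(Br)c2O[C@@H]1c7ccc(OCc9ccccc9)c(OCc9ccccc9)c7 | intermediate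
7 | 5-iodobenzene-1,3-diol | Oc1cc(O)cc(I)c1 | starting material
8 | 1,3-bis(benzyloxy)-5-iodobenzene | Ic1cc(OCc2ccccc2)cc(OCc2ccccc2)c1 | intermediate
9 | 3,4-bis(benzyloxy)benzaldehyde | O=Cc1ccc(OCc2ccccc2)c(OCc2ccccc2)c1 | starting material
10 | allyl methoxymethyl ether | C=CCOCOC | starting material
11 | [(Z)-3-(methoxymethoxy)allyl]bis(isopinocampheyl)borane | COCO/C=C\CB([C@@H]1C[C@@H]2C[C@H]([C@H]1C)C2(C)C)[C@@H]1C[C@@H]2C[C@H]([C@H]1C)C2(C)C | intermediate
12 | (1R,2R)-1-[3,4-bis(benzyloxy)phenyl]-2-(methoxymethoxy)but-3-en-1-ol | C=C[C@@H](OCOC)[C@@H](c1ccc(OCc2ccccc2)c(OCc2ccccc2)c1)O | intermediate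
13 | (1R,2R)-1-[3,4-bis(benzyloxy)phenyl]-1-[3,5-bis(benzyloxy)phenoxy]-2-(methoxymethoxy)but-3-ene | C=C[C@@H](OCOC)[C@@H](c1ccc(OCc2ccccc2)c(OCc2ccccc2)c1)Oc1cc(OCc2ccccc2)cc(OCc2ccccc2)c1 | intermediate
14 | (1R,2R)-1-[3,4-bis(benzyloxy)phenyl]-1-[3,5-bis(benzyloxy)phenoxy]but-3-en-2-ol | C=C[C@@H](O)[C@@H](c1ccc(OCc2ccccc2)c(OCc2ccccc2)c1)Oc1cc(OCc2ccccc2)cc(OCc2ccccc2)c1 | intermediate
15 | (1R,2R)-1-[3,4-bis(benzyloxy)phenyl]-1-[3,5-bis(benzyloxy)phenoxy]-2-(tert-butyldimethylsilyloxy)but-3-ene | C=C[C@@H](O[Si](C)(C)C(C)(C)C)[C@@H](c1ccc(OCc2ccccc2)c(OCc2ccccc2)c1)Oc1cc(OCc2ccccc2)cc(OCc2ccccc2)c1 | intermediate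
16 | (2S,3R)-3-[3,4-bis(benzyloxy)phenyl]-3-[3,5-bis(benzyloxy)phenoxy]-2-(tert-butyldimethylsilyloxy)propanal | O=C[C@@H](O[Si](C)(C)C(C)(C)C)[C@@H](c1ccc(OCc2ccccc2)c(OCc2ccccc2)c1)Oc1cc(OCc2ccccc2)cc(OCc2ccccc2)c1 | intermediate
17 | 8-lithio dimer (6 with lithium in place of bromine) | CC(C)(C)[Si](C)(C)O[C@@H]1[C@@H](c2c(OCc9ccccc9)cc(OCc9ccccc9)c3c2O[C@H](c7ccc(OCc9ccccc9)c(OCc9ccccc9)c7)[C@H](O[Si](C)(C)C(C)(C)C)C3)c2c(OCc9ccccc9)cc(OCc9ccccc9)c([Li])c2O[C@@H]1c7ccc(OCc9ccccc9)c(OCc9ccccc9)c7 | intermediate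
18 | tris-silyl carbinol (open-chain top unit with C3 silyl ether and C4 hydroxyl on C8 of the bis-silyl dimer; both C4 epimers) | CC(C)(C)[Si](C)(C)O[C@@H]1[C@@H](c2c(OCc9ccccc9)cc(OCc9ccccc9)c3c2O[C@H](c7ccc(OCc9ccccc9)c(OCc9ccccc9)c7)[C@H](O[Si](C)(C)C(C)(C)C)C3)c2c(OCc9ccccc9)cc(OCc9ccccc9)c(C(O)[C@@H](O[Si](C)(C)C(C)(C)C)[C@@H](c7ccc(OCc9ccccc9)c(OCc9ccccc9)c7)Oc4cc(OCc9ccccc9)cc(OCc9ccccc9)c4)c2O[C@@H]1c7ccc(OCc9ccccc9)c(OCc9ccccc9)c7 | intermediate
19 | tetraol (18 without the three silyl groups; both C4 epimers) | O[C@@H]1[C@@H](c2c(OCc9ccccc9)cc(OCc9ccccc9)c3c2O[C@H](c7ccc(OCc9ccccc9)c(OCc9ccccc9)c7)[C@H](O)C3)c2c(OCc9ccccc9)cc(OCc9ccccc9)c(C(O)[C@@H](O)[C@@H](c7ccc(OCc9ccccc9)c(OCc9ccccc9)c7)Oc4cc(OCc9ccccc9)cc(OCc9ccccc9)c4)c2O[C@@H]1c7ccc(OCc9ccccc9)c(OCc9ccccc9)c7 | intermediate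
20 | tris-gallate carbinol (open-chain top unit with C2 aryl ether, C3 gallate and C4 hydroxyl on C8 of the bis-gallate dimer; both C4 epimers) | O=C(c8cc(OCc9ccccc9)c(OCc9ccccc9)c(OCc9ccccc9)c8)O[C@@H]1[C@@H](c2c(OCc9ccccc9)cc(OCc9ccccc9)c3c2O[C@H](c7ccc(OCc9ccccc9)c(OCc9ccccc9)c7)[C@H](OC(=O)c8cc(OCc9ccccc9)c(OCc9ccccc9)c(OCc9ccccc9)c8)C3)c2c(OCc9ccccc9)cc(OCc9ccccc9)c(C(O)[C@@H](OC(=O)c8cc(OCc9ccccc9)c(OCc9ccccc9)c(OCc9ccccc9)c8)[C@@H](c7ccc(OCc9ccccc9)c(OCc9ccccc9)c7)Oc4cc(OCc9ccccc9)cc(OCc9ccccc9)c4)c2O[C@@H]1c7ccc(OCc9ccccc9)c(OCc9ccccc9)c7 | intermediate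
21 | trans-4,5-disubstituted 2-aryl-1,3-dioxolan-2-ylium ion bridging C3 and C4 of the open top unit | O=C(c8cc(OCc9ccccc9)c(OCc9ccccc9)c(OCc9ccccc9)c8)O[C@@H]1[C@@H](c2c(OCc9ccccc9)cc(OCc9ccccc9)c3c2O[C@H](c7ccc(OCc9ccccc9)c(OCc9ccccc9)c7)[C@H](OC(=O)c8cc(OCc9ccccc9)c(OCc9ccccc9)c(OCc9ccccc9)c8)C3)c2c(OCc9ccccc9)cc(OCc9ccccc9)c([C@@H]5[O+]=C(c8cc(OCc9ccccc9)c(OCc9ccccc9)c(OCc9ccccc9)c8)O[C@H]5[C@@H](c7ccc(OCc9ccccc9)c(OCc9ccccc9)c7)Oc4cc(OCc9ccccc9)cc(OCc9ccccc9)c4)c2O[C@@H]1c7ccc(OCc9ccccc9)c(OCc9ccccc9)c7 | intermediate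
22 | perbenzylated procyanidin C1 3,3′,3″-tri-O-gallate (twenty-one benzyl ethers) | O=C(c8cc(OCc9ccccc9)c(OCc9ccccc9)c(OCc9ccccc9)c8)O[C@@H]1[C@@H](c2c(OCc9ccccc9)cc(OCc9ccccc9)c3c2O[C@H](c7ccc(OCc9ccccc9)c(OCc9ccccc9)c7)[C@H](OC(=O)c8cc(OCc9ccccc9)c(OCc9ccccc9)c(OCc9ccccc9)c8)C3)c2c(OCc9ccccc9)cc(OCc9ccccc9)c([C@H]3c4c(OCc9ccccc9)cc(OCc9ccccc9)cc4O[C@H](c7ccc(OCc9ccccc9)c(OCc9ccccc9)c7)[C@@H]3OC(=O)c8cc(OCc9ccccc9)c(OCc9ccccc9)c(OCc9ccccc9)c8)c2O[C@@H]1c7ccc(OCc9ccccc9)c(OCc9ccccc9)c7 | intermediate
23 | procyanidin C1 3,3′,3″-tri-O-gallate | O=C(O[C@@H]1[C@@H](c2c(O)cc(O)c3c2O[C@H](c2ccc(O)c(O)c2)[C@H](OC(=O)c2cc(O)c(O)c(O)c2)C3)c2c(O)cc(O)c([C@H]3c4c(O)cc(O)cc4O[C@H](c4ccc(O)c(O)c4)[C@@H]3OC(=O)c3cc(O)c(O)c(O)c3)c2O[C@@H]1c1ccc(O)c(O)c1)c1cc(O)c(O)c(O)c1 | target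

## Step count and least certain steps

Total: 16 steps. Longest linear sequence: 10 steps (steps 1–5 and 12–16 from (−)-epicatechin; the branch from aldehyde 9 through steps 7–16 is equally long).

**Step 15 (key step).** The most likely failure is loss of facial control at C4. The open cation may close directly without passing through 21, or 21 may be too stable to be opened by the arene and hydrolyse on work-up with ester migration. Both follow from the fact that participation and ring closure compete for the same cation. The fallback builds the top ring from the chiral pool. It sets out from 6 and 4. Lithiation of 6 as in step 12, then quenching with methanol, would give the debrominated bis-silyl dimer F1. TMSOTf-catalysed coupling of excess F1 with 4 would give the tris-silyl perbenzylated trimer F2. TBAF would free the triol F3, and threefold esterification with 3,4,5-tris(benzyloxy)benzoic acid (DCC, DMAP) would return to the route at 22.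

**Step 14.** Acylation may be incomplete at the hindered middle C3 hydroxyl, or may spill over onto the C4 hydroxyl, because the steric difference between these two positions is not large. The fallback abandons the free carbinol. From 19, exhaustive esterification with a large excess of the same acid, DCC and DMAP at 40 °C would give the tetra-ester F4. Its benzylic C4 gallate is itself the leaving group under Zn(OTf)2 (TMSOTf if ionisation is slow) and leads to the same ion 21. This returns to the route at 22.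

**Step 12.** The hindered aryllithium may act as a base, removing the α-proton of the aldehyde; elimination of the β-aryloxide would then follow instead of addition. The fallback uses acyl substitution and reduction. From 16, oxidation with NaClO2, NaH2PO4 and 2-methyl-2-butene would give the acid F5. Coupling with N,O-dimethylhydroxylamine hydrochloride (EDC, HOBt) would give the Weinreb amide F6, whose α-proton is less acidic. Addition of 17 would give the ketone F7, and reduction with NaBH4 and CeCl3·7H2O at low temperature would return to the route at 18.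

**Step 8.** The C–O coupling of this β-branched secondary benzylic alcohol may be slow, so that reduction of the aryl iodide or decomposition of the alkoxide at 90 °C takes over. The fallback makes the same bond by substitution at carbon. From 12, Dess–Martin oxidation would give the ketone F8. Chelation-controlled reduction with Zn(BH4)2 would give the anti alcohol F9. A Mitsunobu reaction (PPh3, diisopropyl azodicarboxylate) with purchased 3,5-bis(benzyloxy)phenol, with inversion at the benzylic carbon, would return to the route at 13.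

## Further compounds

F1 | step 15 | debrominated bis-silyl dimer: 5,7,3′,4′-tetra-O-benzyl-3-O-TBS-epicatechin-(4β→8)-5,7,3′,4′-tetra-O-benzyl-3-O-TBS-epicatechin | CC(C)(C)[Si](C)(C)O[C@@H]1[C@@H](c2c(OCc9ccccc9)cc(OCc9ccccc9)c3c2O[C@H](c7ccc(OCc9ccccc9)c(OCc9ccccc9)c7)[C@H](O[Si](C)(C)C(C)(C)C)C3)c2c(OCc9ccccc9)cc(OCc9ccccc9)cc2O[C@@H]1c7ccc(OCc9ccccc9)c(OCc9ccccc9)c7
F2 | step 15 | dodeca-O-benzyl-3,3′,3″-tris-O-TBS-procyanidin C1 | CC(C)(C)[Si](C)(C)O[C@@H]1[C@@H](c2c(OCc9ccccc9)cc(OCc9ccccc9)c3c2O[C@H](c7ccc(OCc9ccccc9)c(OCc9ccccc9)c7)[C@H](O[Si](C)(C)C(C)(C)C)C3)c2c(OCc9ccccc9)cc(OCc9ccccc9)c([C@H]3c4c(OCc9ccccc9)cc(OCc9ccccc9)cc4O[C@H](c7ccc(OCc9ccccc9)c(OCc9ccccc9)c7)[C@@H]3O[Si](C)(C)C(C)(C)C)c2O[C@@H]1c7ccc(OCc9ccccc9)c(OCc9ccccc9)c7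
F3 | step 15 | dodeca-O-benzylprocyanidin C1 (three free C3 hydroxyls) | O[C@@H]1[C@@H](c2c(OCc9ccccc9)cc(OCc9ccccc9)c3c2O[C@H](c7ccc(OCc9ccccc9)c(OCc9ccccc9)c7)[C@H](O)C3)c2c(OCc9ccccc9)cc(OCc9ccccc9)c([C@H]3c4c(OCc9ccccc9)cc(OCc9ccccc9)cc4O[C@H](c7ccc(OCc9ccccc9)c(OCc9ccccc9)c7)[C@@H]3O)c2O[C@@H]1c7ccc(OCc9ccccc9)c(OCc9ccccc9)c7
F4 | step 14 | tetra-ester: 20 with a fourth 3,4,5-tris(benzyloxy)benzoate on the C4 oxygen (both C4 epimers) | O=C(c8cc(OCc9ccccc9)c(OCc9ccccc9)c(OCc9ccccc9)c8)O[C@@H]1[C@@H](c2c(OCc9ccccc9)cc(OCc9ccccc9)c3c2O[C@H](c7ccc(OCc9ccccc9)c(OCc9ccccc9)c7)[C@H](OC(=O)c8cc(OCc9ccccc9)c(OCc9ccccc9)c(OCc9ccccc9)c8)C3)c2c(OCc9ccccc9)cc(OCc9ccccc9)c(C(OC(=O)c8cc(OCc9ccccc9)c(OCc9ccccc9)c(OCc9ccccc9)c8)[C@@H](OC(=O)c8cc(OCc9ccccc9)c(OCc9ccccc9)c(OCc9ccccc9)c8)[C@@H](c7ccc(OCc9ccccc9)c(OCc9ccccc9)c7)Oc4cc(OCc9ccccc9)cc(OCc9ccccc9)c4)c2O[C@@H]1c7ccc(OCc9ccccc9)c(OCc9ccccc9)c7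
F5 | step 12 | (2S,3R)-3-[3,4-bis(benzyloxy)phenyl]-3-[3,5-bis(benzyloxy)phenoxy]-2-(tert-butyldimethylsilyloxy)propanoic acid | OC(=O)[C@@H](O[Si](C)(C)C(C)(C)C)[C@@H](c1ccc(OCc2ccccc2)c(OCc2ccccc2)c1)Oc1cc(OCc2ccccc2)cc(OCc2ccccc2)c1
F6 | step 12 | (2S,3R)-3-[3,4-bis(benzyloxy)phenyl]-3-[3,5-bis(benzyloxy)phenoxy]-2-(tert-butyldimethylsilyloxy)-N-methoxy-N-methylpropanamide | CON(C)C(=O)[C@@H](O[Si](C)(C)C(C)(C)C)[C@@H](c1ccc(OCc2ccccc2)c(OCc2ccccc2)c1)Oc1cc(OCc2ccccc2)cc(OCc2ccccc2)c1
F7 | step 12 | C4 ketone corresponding to 18 | CC(C)(C)[Si](C)(C)O[C@@H]1[C@@H](c2c(OCc9ccccc9)cc(OCc9ccccc9)c3c2O[C@H](c7ccc(OCc9ccccc9)c(OCc9ccccc9)c7)[C@H](O[Si](C)(C)C(C)(C)C)C3)c2c(OCc9ccccc9)cc(OCc9ccccc9)c(C(=O)[C@@H](O[Si](C)(C)C(C)(C)C)[C@@H](c7ccc(OCc9ccccc9)c(OCc9ccccc9)c7)Oc4cc(OCc9ccccc9)cc(OCc9ccccc9)c4)c2O[C@@H]1c7ccc(OCc9ccccc9)c(OCc9ccccc9)c7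
F8 | step 8 | (R)-1-[3,4-bis(benzyloxy)phenyl]-2-(methoxymethoxy)but-3-en-1-one | C=C[C@@H](OCOC)C(=O)c1ccc(OCc2ccccc2)c(OCc2ccccc2)c1
F9 | step 8 | (1S,2R)-1-[3,4-bis(benzyloxy)phenyl]-2-(methoxymethoxy)but-3-en-1-ol | C=C[C@@H](OCOC)[C@H](c1ccc(OCc2ccccc2)c(OCc2ccccc2)c1)O
A1 | alternative 1 | top unit carrying the new middle A ring as a 2-substituted 5-benzyloxy-3-(triisopropylsilyloxy)phenol | Oc1cc(OCc9ccccc9)cc(O[Si](C(C)C)(C(C)C)C(C)C)c1[C@H]3c4c(OCc9ccccc9)cc(OCc9ccccc9)cc4O[C@H](c7ccc(OCc9ccccc9)c(OCc9ccccc9)c7)[C@@H]3O[Si](C)(C)C(C)(C)C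
A2 | alternative 1 | 3-(benzyloxy)cyclobut-2-enone | O=C1CC(OCc2ccccc2)=C1
A3 | alternative 1 | 5,7,3′,4′-tetra-O-benzyl-3-O-TBS-epicatechin carrying a (triisopropylsilyloxy)ethynyl group at C4 (trans to C3–O) | CC(C)[Si](C(C)C)(C(C)C)OC#C[C@H]3c4c(OCc9ccccc9)cc(OCc9ccccc9)cc4O[C@H](c7ccc(OCc9ccccc9)c(OCc9ccccc9)c7)[C@@H]3O[Si](C)(C)C(C)(C)C
A4 | alternative 2 | trimer with the top unit as a 4-aryl-flav-2-ene | CC(C)(C)[Si](C)(C)O[C@@H]1[C@@H](c2c(OCc9ccccc9)cc(OCc9ccccc9)c3c2O[C@H](c7ccc(OCc9ccccc9)c(OCc9ccccc9)c7)[C@H](O[Si](C)(C)C(C)(C)C)C3)c2c(OCc9ccccc9)cc(OCc9ccccc9)c([C@H]3c4c(OCc9ccccc9)cc(OCc9ccccc9)cc4OC(c7ccc(OCc9ccccc9)c(OCc9ccccc9)c7)=C3)c2O[C@@H]1c7ccc(OCc9ccccc9)c(OCc9ccccc9)c7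
A5 | alternative 2 | metathesis diene: dimer carrying on C8 a 1-arylprop-2-enyl group whose aryl ring bears an ortho 1-arylvinyl ether | CC(C)(C)[Si](C)(C)O[C@@H]1[C@@H](c2c(OCc9ccccc9)cc(OCc9ccccc9)c3c2O[C@H](c7ccc(OCc9ccccc9)c(OCc9ccccc9)c7)[C@H](O[Si](C)(C)C(C)(C)C)C3)c2c(OCc9ccccc9)cc(OCc9ccccc9)c([C@H](C=C)c4c(OCc9ccccc9)cc(OCc9ccccc9)cc4OC(=C)c7ccc(OCc9ccccc9)c(OCc9ccccc9)c7)c2O[C@@H]1c7ccc(OCc9ccccc9)c(OCc9ccccc9)c7
A6 | alternative 3 | perbenzylated trimer with a free C3 hydroxyl on the top unit and gallates on the middle and bottom units | O=C(c8cc(OCc9ccccc9)c(OCc9ccccc9)c(OCc9ccccc9)c8)O[C@@H]1[C@@H](c2c(OCc9ccccc9)cc(OCc9ccccc9)c3c2O[C@H](c7ccc(OCc9ccccc9)c(OCc9ccccc9)c7)[C@H](OC(=O)c8cc(OCc9ccccc9)c(OCc9ccccc9)c(OCc9ccccc9)c8)C3)c2c(OCc9ccccc9)cc(OCc9ccccc9)c([C@H]3c4c(OCc9ccccc9)cc(OCc9ccccc9)cc4O[C@H](c7ccc(OCc9ccccc9)c(OCc9ccccc9)c7)[C@@H]3O)c2O[C@@H]1c7ccc(OCc9ccccc9)c(OCc9ccccc9)c7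
A7 | alternative 3 | cis-epoxide with a free ortho phenol on the top A ring, on C8 of the bis-gallate dimer | O=C(c8cc(OCc9ccccc9)c(OCc9ccccc9)c(OCc9ccccc9)c8)O[C@@H]1[C@@H](c2c(OCc9ccccc9)cc(OCc9ccccc9)c3c2O[C@H](c7ccc(OCc9ccccc9)c(OCc9ccccc9)c7)[C@H](OC(=O)c8cc(OCc9ccccc9)c(OCc9ccccc9)c(OCc9ccccc9)c8)C3)c2c(OCc9ccccc9)cc(OCc9ccccc9)c([C@@H](c4c(OCc9ccccc9)cc(OCc9ccccc9)cc4O)[C@H]5O[C@H]5c7ccc(OCc9ccccc9)c(OCc9ccccc9)c7)c2O[C@@H]1c7ccc(OCc9ccccc9)c(OCc9ccccc9)c7
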